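**Plan**
1. Retrosynthesis: the seven O–CH3 bonds are cut last. Then, in each 2,3-dihydrobenzofuran (upper unit: benzo ring A and furan ring B, carrying the stilbene; lower unit: benzo ring C and furan ring D), the O1–C2 ether bond is cut. Then the C3–aryl and C2–aryl bonds of each ArCH(O)–CH(Ar)(Ar) unit are cut, leaving an (E)-styryl iodide, a 4-methoxyphenylboron ester and an aryl electrophile.
2. Enabling feature: in rings B and D alike, C2 carries O1 and a 4-oxyphenyl group and C3 carries two aryl groups. This array is what anti addition of a boron-bound aryl (to C2) and an aryl–palladium (to C3) across an (E)-β-aryl alkenylboron ate complex leaves; boron then becomes the oxygen on C2.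
3. Forward, lower half first: conjunctive coupling of a 3,5-dimethoxystyryl ate complex with a symmetric 2,6-bis(MOMO)aryl bromide, C–B oxidation, then acid closure of ring D by either of two equivalent phenols. The phenol left at C4 of ring C becomes a triflate.
4. That triflate is the electrophile of a second conjunctive coupling with the ate complex of the stilbene-bearing ring-A styryl unit, which joins the halves at the C3(ring B)–C4(ring C) bond. Oxidation, acid closure of ring B and BBr3 demethylation finish the route.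
5. Stereochemistry: C3 of rings B and D comes from ligand control (the two MandyPhos enantiomers) in the conjunctive couplings. C2 of both rings comes from acid (SN1) closure to the 2,3-trans isomer. Both alkenes are (E) from Heck and Takai reactions.

Key step: step 12

Assumption: the facial sense of the MandyPhos-controlled aryl–palladium addition is taken over from β-alkyl alkenyl–B(mac) ate complexes. (Sp,Sp)-MandyPhos is written for step 12. Because the aryl group that later closes the ring is the alkene substituent in step 12 but the electrophile in step 6, the mirror-image ligand (Rp,Rp)-MandyPhos is written for step 6. If a test run shows the other sense, the two ligands are exchanged.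
Remark: MandyPhos = 1,1'-bis[bis(4-methoxy-3,5-dimethylphenyl)phosphino]-2,2'-bis[α-(dimethylamino)benzyl]ferrocene; mac = the diolate of cis-1,2-dimethyl-1,2-dihydroacenaphthylene-1,2-diol (compound 8).

**Step 1**
Reactants: 1 5-methoxyresorcinol (5-methoxybenzene-1,3-diol)
Product: 2 1-methoxy-3,5-bis(methoxymethoxy)benzene
Conditions: MOMCl, iPr2NEt, CH2Cl2, 0 °C to rt
Reagents that add atoms: chloromethyl methyl ether (MOMCl), COCCl
Why: O-Alkylation of both phenols with MOMCl gives the bis-acetal, whose OMOM groups serve as ortho-directing groups in step 2 and as acid-labile masks of the ring-closing oxygens in step 7.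

**Step 2**
Reactants: 2 1-methoxy-3,5-bis(methoxymethoxy)benzene
Product: 4 2-bromo-5-methoxy-1,3-bis(methoxymethoxy)benzene, via aryllithium 3 (not isolated)
Conditions: n-BuLi, THF, 0 °C; then BrCH2CH2Br, −78 °C to rt
Reagents that add atoms: 1,2-dibromoethane, BrCCBr
Why: Directed ortho-metalation removes the proton between the two OMOM groups (the site coordinated by both acetal oxygens), and the aryllithium takes bromine from 1,2-dibromoethane with loss of ethene.

**Step 3**
Reactants: 5 3,5-dimethoxybenzaldehyde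
Product: 6 1-[(E)-2-iodoethenyl]-3,5-dimethoxybenzene
Conditions: CrCl2, CHI3, THF/1,4-dioxane, 0 °C to rt
Reagents that add atoms: iodoform, IC(I)I
Why: Takai olefination: the gem-dichromium species formed from CHI3 and divalent chromium adds to the aldehyde and eliminates to the (E)-alkenyl iodide, the geometry favoured for aryl aldehydes.

**Step 4**
Reactants: 7 acenaphthoquinone (acenaphthylene-1,2-dione)
Product: 8 cis-1,2-dimethyl-1,2-dihydroacenaphthylene-1,2-diol (meso, the mac diol)
Conditions: AlMe3, toluene, 0 °C to rt; then aqueous potassium sodium tartrate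
Reagents that add atoms: trimethylaluminium, C[Al](C)C
Why: Twofold 1,2-addition of methyl to the 1,2-diketone gives the ditertiary diol, of which the cis (meso) isomer is the expected main product and is purified by crystallisation.

**Step 5**
Reactants: 9 4-methoxyphenylboronic acid; 8 cis-1,2-dimethyl-1,2-dihydroacenaphthylene-1,2-diol
Product: 10 4-methoxyphenylboronic acid mac ester, 4-MeOC6H4–B(mac)
Conditions: toluene, reflux, Dean–Stark trap
Reagents that add atoms: none
Why: Condensation of the boronic acid with the cis-diol, driven by azeotropic removal of water, gives the five-membered cyclic boronic ester.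

**Step 6**
Reactants: 6 1-[(E)-2-iodoethenyl]-3,5-dimethoxybenzene; 10 4-MeOC6H4–B(mac); 4 2-bromo-5-methoxy-1,3-bis(methoxymethoxy)benzene
Product: 14 (1S,2S)-2-(3,5-dimethoxyphenyl)-2-[4-methoxy-2,6-bis(methoxymethoxy)phenyl]-1-(4-methoxyphenyl)ethan-1-ol, via alkenyllithium 11 (not isolated), via lithium borate 12 (not isolated), via boronic ester 13 (not isolated)
Conditions: 6, t-BuLi (2 equiv), Et2O, −78 °C; 10, −78 °C to rt; then THF, Pd(OAc)2 (3 mol%), (Rp,Rp)-MandyPhos, 4, KOTf, 60 °C; then NaOH, H2O2, 0 °C to rt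
Reagents that add atoms: hydrogen peroxide, OO
Why: Proposed new method: iodine–lithium exchange gives alkenyllithium 11, which adds to the boron of 10 to give the ate complex 12; its boron-bearing alkene binds the cationic aryl–palladium formed from 4 (bromide and iodide are taken out by KOTf), the 4-methoxyphenyl group shifts from boron to the α-carbon anti to palladium while palladium bonds to the benzylic β-carbon, reductive elimination makes the diarylmethine carbon–aryl bond with the ligand fixing the (S) centre, and alkaline H2O2 converts carbon–boron into carbon–oxygen with retention; the closest known reaction type is the palladium/MandyPhos conjunctive cross-coupling of β-alkyl alkenyl–B(mac) ate complexes with aryl triflates or halides, stretched here to a β-aryl alkene and a 2,6-dialkoxyaryl bromide, whose two small ortho oxygens flank but do not block the palladium–carbon bond.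

**Step 7**
Reactants: 14 (1S,2S)-2-(3,5-dimethoxyphenyl)-2-[4-methoxy-2,6-bis(methoxymethoxy)phenyl]-1-(4-methoxyphenyl)ethan-1-ol
Product: 15 (2S,3S)-3-(3,5-dimethoxyphenyl)-6-methoxy-2-(4-methoxyphenyl)-2,3-dihydro-1-benzofuran-4-ol
Conditions: HCl (cat.), MeOH/THF, 50 °C
Reagents that add atoms: none
Why: Acid cleaves both MOM acetals and ionises the 4-methoxybenzylic alcohol to a quinoid cation that either of the two equivalent phenols captures (5-exo-trig) anti to the C3 aryl group, so ring D closes 2,3-trans, C2 becomes (S) by substrate control from C3, and the untouched phenol remains at C4.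

**Step 8**
Reactants: 15 (2S,3S)-3-(3,5-dimethoxyphenyl)-6-methoxy-2-(4-methoxyphenyl)-2,3-dihydro-1-benzofuran-4-ol
Product: 16 (2S,3S)-3-(3,5-dimethoxyphenyl)-6-methoxy-2-(4-methoxyphenyl)-2,3-dihydro-1-benzofuran-4-yl trifluoromethanesulfonate
Conditions: Tf2O, pyridine, CH2Cl2, 0 °C
Reagents that add atoms: trifluoromethanesulfonic anhydride, O=S(=O)(OS(=O)(=O)C(F)(F)F)C(F)(F)F
Why: Sulfonylation of the phenol with Tf2O in the presence of pyridine gives the aryl triflate without touching the two stereocentres.

**Step 9**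
Reactants: 17 5-bromo-2-hydroxybenzaldehyde
Product: 18 5-bromo-2-(methoxymethoxy)benzaldehyde
Conditions: MOMCl, iPr2NEt, CH2Cl2, 0 °C to rt
Reagents that add atoms: chloromethyl methyl ether (MOMCl), COCCl
Why: O-Alkylation with MOMCl masks the oxygen that later closes ring B and prevents phenoxide formation in the basic and organometallic steps.

**Step 10**
Reactants: 18 5-bromo-2-(methoxymethoxy)benzaldehyde; 19 3,5-dimethoxystyrene
Product: 20 5-[(E)-2-(3,5-dimethoxyphenyl)ethenyl]-2-(methoxymethoxy)benzaldehyde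
Conditions: Pd(OAc)2, P(o-tol)3, Et3N, DMF, 100 °C
Reagents that add atoms: none
Why: Mizoroki–Heck reaction: oxidative addition to the aryl bromide, syn insertion of the styrene and syn β-hydride elimination give the (E)-stilbene, the aldehyde and the acetal being inert.

**Step 11**
Reactants: 20 5-[(E)-2-(3,5-dimethoxyphenyl)ethenyl]-2-(methoxymethoxy)benzaldehyde
Product: 21 4-[(E)-2-(3,5-dimethoxyphenyl)ethenyl]-2-[(E)-2-iodoethenyl]-1-(methoxymethoxy)benzene
Conditions: CrCl2, CHI3, THF/1,4-dioxane, 0 °C to rt
Reagents that add atoms: iodoform, IC(I)I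
Why: Takai olefination converts the aldehyde into the (E)-alkenyl iodide with the E preference of aryl aldehydes, and the stilbene, having no carbonyl group, is not touched by the chromium reagent.

**Step 12**
Reactants: 21 4-[(E)-2-(3,5-dimethoxyphenyl)ethenyl]-2-[(E)-2-iodoethenyl]-1-(methoxymethoxy)benzene; 10 4-MeOC6H4–B(mac); 16 (2S,3S)-3-(3,5-dimethoxyphenyl)-6-methoxy-2-(4-methoxyphenyl)-2,3-dihydro-1-benzofuran-4-yl trifluoromethanesulfonate
Product: 25 (1R,2S)-2-[(2S,3S)-3-(3,5-dimethoxyphenyl)-6-methoxy-2-(4-methoxyphenyl)-2,3-dihydro-1-benzofuran-4-yl]-2-{5-[(E)-2-(3,5-dimethoxyphenyl)ethenyl]-2-(methoxymethoxy)phenyl}-1-(4-methoxyphenyl)ethan-1-ol, via alkenyllithium 22 (not isolated), via lithium borate 23 (not isolated), via boronic ester 24 (not isolated)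
Conditions: 21, t-BuLi (2 equiv), Et2O, −78 °C; 10, −78 °C to rt; then THF, Pd(OAc)2 (5 mol%), (Sp,Sp)-MandyPhos, 16, KOTf, 60 °C; then NaOH, H2O2, 0 °C to rt
Reagents that add atoms: hydrogen peroxide, OO
Why: Proposed new method: iodine–lithium exchange of 21 and addition of alkenyllithium 22 to the boron of 10 give the ate complex 23; zerovalent palladium inserts into the carbon–oxygen bond of triflate 16, the cationic aryl–palladium binds the boron-bearing alkene of 23, the 4-methoxyphenyl group shifts from boron to the α-carbon anti-periplanar to palladium, which bonds to the benzylic β-carbon, and reductive elimination with retention forms the bond between C3 of the future ring B and C4 of ring C, after which alkaline H2O2 turns carbon–boron into carbon–oxygen with retention. The closest known reaction type is the palladium/MandyPhos-catalysed enantio- and diastereoselective conjunctive cross-coupling of β-alkyl alkenyl–B(mac) ate complexes with aryl triflates, and what is new is the β-aryl alkene (a benzylic palladium intermediate) together with an ortho-substituted, stereogenic aryl triflate. No ring is closed in this step, because ring B is closed only in step 13. The new diarylmethine centre (S) is controlled by the ligand, which selects the alkene face that the aryl–palladium attacks, and the new boron-bearing centre (R, later the carbinol) follows from the anti mode of addition across the (E)-alkene, is retained in the oxidation and is reset in step 13, so only the first of the two must be right. The step needs the metallate shift to win over direct Suzuki-type transfer of the alkenyl or aryl group from boron, which the hindered mac diolate secures, and it needs reaction at the boron-bearing alkene and not at the stilbene, which carries no boron to drive the shift and binds the cationic palladium less well. It also needs the catalyst to override the stereocentres of 16, which sit three and four bonds from palladium, and it needs β-hydride elimination from the benzylic palladium to stay slow, which the chelating bisphosphine secures by leaving no free cis site.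

**Step 13**
Reactants: 25 (1R,2S)-2-[(2S,3S)-3-(3,5-dimethoxyphenyl)-6-methoxy-2-(4-methoxyphenyl)-2,3-dihydro-1-benzofuran-4-yl]-2-{5-[(E)-2-(3,5-dimethoxyphenyl)ethenyl]-2-(methoxymethoxy)phenyl}-1-(4-methoxyphenyl)ethan-1-ol
Product: 26 (2S,3S)-3-[(2S,3S)-3-(3,5-dimethoxyphenyl)-6-methoxy-2-(4-methoxyphenyl)-2,3-dihydro-1-benzofuran-4-yl]-5-[(E)-2-(3,5-dimethoxyphenyl)ethenyl]-2-(4-methoxyphenyl)-2,3-dihydro-1-benzofuran (hepta-O-methyl ether of the target)
Conditions: HCl (cat.), MeOH/THF, 40 °C
Reagents that add atoms: none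
Why: Acid cleaves the MOM acetal and ionises the 4-methoxybenzylic alcohol, and the freed ortho phenol of ring A captures the quinoid cation (5-exo-trig) anti to the C3 aryl group, so ring B closes 2,3-trans and C2 becomes (S) by substrate control whatever the carbinol configuration.

**Step 14**
Reactants: 26 hepta-O-methyl ether of the target
Product: 27 trans-diptoindonesin B
Conditions: BBr3, CH2Cl2, −78 °C to rt; then H2O
Reagents that add atoms: none
Why: Lewis-acid ether cleavage: BBr3 binds each methoxy oxygen and bromide attacks the methyl group, which frees the seven phenols on hydrolysis, while the C3 centres cannot ionise and the C2 centres, should their benzylic ether bonds open reversibly, re-close to the stable trans rings already present.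

**Compound list**
1 | 5-methoxyresorcinol | COc1cc(O)cc(O)c1 | starting material
2 | 1-methoxy-3,5-bis(methoxymethoxy)benzene | COCOc1cc(OC)cc(OCOC)c1 | intermediate
3 | [4-methoxy-2,6-bis(methoxymethoxy)phenyl]lithium | COCOc1cc(OC)cc(OCOC)c1[Li] | intermediate (not isolated)
4 | 2-bromo-5-methoxy-1,3-bis(methoxymethoxy)benzene | COCOc1cc(OC)cc(OCOC)c1Br | intermediate
5 | 3,5-dimethoxybenzaldehyde | COc1cc(C=O)cc(OC)c1 | starting material
6 | 1-[(E)-2-iodoethenyl]-3,5-dimethoxybenzene | COc1cc(/C=C/I)cc(OC)c1 | intermediate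
7 | acenaphthoquinone | O=C1C(=O)c2cccc3cccc1c23 | starting material
8 | cis-1,2-dimethyl-1,2-dihydroacenaphthylene-1,2-diol (meso, mac diol) | C[C@@]1(O)c2cccc3cccc(c23)[C@]1(C)O | intermediate
9 | 4-methoxyphenylboronic acid | COc1ccc(cc1)B(O)O | starting material
10 | 4-methoxyphenylboronic acid mac ester, 4-MeOC6H4–B(mac) | COc1ccc(cc1)B1O[C@]2(C)c3cccc4cccc(c34)[C@]2(C)O1 | intermediate
11 | [(E)-2-(3,5-dimethoxyphenyl)ethenyl]lithium | COc1cc(/C=C/[Li])cc(OC)c1 | intermediate (not isolated)
12 | lithium [(E)-2-(3,5-dimethoxyphenyl)ethenyl](4-methoxyphenyl)(mac-diolato)borate | COc1cc(/C=C/[B-]2(c3ccc(OC)cc3)O[C@]3(C)c4cccc5cccc(c45)[C@]3(C)O2)cc(OC)c1.[Li+] | intermediate (not isolated)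
13 | mac ester of (1S,2S)-2-(3,5-dimethoxyphenyl)-2-[4-methoxy-2,6-bis(methoxymethoxy)phenyl]-1-(4-methoxyphenyl)ethylboronic acid | COc1ccc(cc1)[C@@H](B1O[C@]2(C)c3cccc4cccc(c34)[C@]2(C)O1)[C@@H](c1cc(OC)cc(OC)c1)c1c(OCOC)cc(OC)cc1OCOC | intermediate (not isolated)
14 | (1S,2S)-2-(3,5-dimethoxyphenyl)-2-[4-methoxy-2,6-bis(methoxymethoxy)phenyl]-1-(4-methoxyphenyl)ethan-1-ol | COc1ccc(cc1)[C@@H](O)[C@@H](c1cc(OC)cc(OC)c1)c1c(OCOC)cc(OC)cc1OCOC | intermediate
15 | (2S,3S)-3-(3,5-dimethoxyphenyl)-6-methoxy-2-(4-methoxyphenyl)-2,3-dihydro-1-benzofuran-4-ol | Oc1cc(OC)cc2c1[C@H](c1cc(OC)cc(OC)c1)[C@@H](c1ccc(OC)cc1)O2 | intermediate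
16 | (2S,3S)-3-(3,5-dimethoxyphenyl)-6-methoxy-2-(4-methoxyphenyl)-2,3-dihydro-1-benzofuran-4-yl trifluoromethanesulfonate | FC(F)(F)S(=O)(=O)Oc1cc(OC)cc2c1[C@H](c1cc(OC)cc(OC)c1)[C@@H](c1ccc(OC)cc1)O2 | intermediate
17 | 5-bromo-2-hydroxybenzaldehyde | O=Cc1cc(Br)ccc1O | starting material
18 | 5-bromo-2-(methoxymethoxy)benzaldehyde | COCOc1ccc(Br)cc1C=O | intermediate
19 | 3,5-dimethoxystyrene | C=Cc1cc(OC)cc(OC)c1 | starting material
20 | 5-[(E)-2-(3,5-dimethoxyphenyl)ethenyl]-2-(methoxymethoxy)benzaldehyde | COCOc1ccc(/C=C/c2cc(OC)cc(OC)c2)cc1C=O | intermediate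
21 | 4-[(E)-2-(3,5-dimethoxyphenyl)ethenyl]-2-[(E)-2-iodoethenyl]-1-(methoxymethoxy)benzene | COCOc1ccc(/C=C/c2cc(OC)cc(OC)c2)cc1/C=C/I | intermediate
22 | [(E)-2-{5-[(E)-2-(3,5-dimethoxyphenyl)ethenyl]-2-(methoxymethoxy)phenyl}ethenyl]lithium | COCOc1ccc(/C=C/c2cc(OC)cc(OC)c2)cc1/C=C/[Li] | intermediate (not isolated)
23 | lithium [(E)-2-{5-[(E)-2-(3,5-dimethoxyphenyl)ethenyl]-2-(methoxymethoxy)phenyl}ethenyl](4-methoxyphenyl)(mac-diolato)borate | COCOc1ccc(/C=C/c2cc(OC)cc(OC)c2)cc1/C=C/[B-]1(c2ccc(OC)cc2)O[C@]2(C)c3cccc4cccc(c34)[C@]2(C)O1.[Li+] | intermediate (not isolated)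
24 | mac ester of (1R,2S)-2-[(2S,3S)-3-(3,5-dimethoxyphenyl)-6-methoxy-2-(4-methoxyphenyl)-2,3-dihydro-1-benzofuran-4-yl]-2-{5-[(E)-2-(3,5-dimethoxyphenyl)ethenyl]-2-(methoxymethoxy)phenyl}-1-(4-methoxyphenyl)ethylboronic acid | COc1ccc(cc1)[C@H](B1O[C@]2(C)c3cccc4cccc(c34)[C@]2(C)O1)[C@H](c1cc(/C=C/c2cc(OC)cc(OC)c2)ccc1OCOC)c1cc(OC)cc2c1[C@H](c1cc(OC)cc(OC)c1)[C@@H](c1ccc(OC)cc1)O2 | intermediate (not isolated)
25 | (1R,2S)-2-[(2S,3S)-3-(3,5-dimethoxyphenyl)-6-methoxy-2-(4-methoxyphenyl)-2,3-dihydro-1-benzofuran-4-yl]-2-{5-[(E)-2-(3,5-dimethoxyphenyl)ethenyl]-2-(methoxymethoxy)phenyl}-1-(4-methoxyphenyl)ethan-1-ol | COc1ccc(cc1)[C@H](O)[C@H](c1cc(/C=C/c2cc(OC)cc(OC)c2)ccc1OCOC)c1cc(OC)cc2c1[C@H](c1cc(OC)cc(OC)c1)[C@@H](c1ccc(OC)cc1)O2 | intermediate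
26 | (2S,3S)-3-[(2S,3S)-3-(3,5-dimethoxyphenyl)-6-methoxy-2-(4-methoxyphenyl)-2,3-dihydro-1-benzofuran-4-yl]-5-[(E)-2-(3,5-dimethoxyphenyl)ethenyl]-2-(4-methoxyphenyl)-2,3-dihydro-1-benzofuran | COc1ccc([C@H]2Oc3ccc(/C=C/c4cc(OC)cc(OC)c4)cc3[C@@H]2c2cc(OC)cc3c2[C@H](c2cc(OC)cc(OC)c2)[C@@H](c2ccc(OC)cc2)O3)cc1 | intermediate
27 | trans-diptoindonesin B | Oc1ccc([C@H]2Oc3ccc(/C=C/c4cc(O)cc(O)c4)cc3[C@@H]2c2cc(O)cc3c2[C@H](c2cc(O)cc(O)c2)[C@@H](c2ccc(O)cc2)O3)cc1 | target

**Step count**
Total steps: 14. Longest linear sequence: 8 steps (1, 2, 6, 7, 8, 12, 13, 14).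

**Steps most likely to fail**

1. Step 12 (bears the label). What may go wrong: direct transfer of the alkenyl or aryl group from boron to palladium (Suzuki-type coupling) in place of the metallate shift, because the bulky aryl–palladium binds the β-aryl alkene poorly. Facial control may also be lost through the stereocentres of the electrophile or through isomerisation of the benzylic palladium intermediate. The fallback uses known chemistry, sets out from 16 and 20 and returns at 26. Miyaura borylation of 16 (PdCl2(dppf), bis(pinacolato)diboron, KOAc, dioxane, 90 °C) should give the pinacol boronic ester F1. Rhodium-catalysed 1,2-addition of F1 to aldehyde 20 ([Rh(cod)OH]2, aqueous KOH, dioxane, 80 °C) should give the diarylmethanol F2 as a mixture of carbinol epimers, which is of no consequence. p-Toluenesulfinic acid with catalytic TsOH in MeOH/CH2Cl2 should remove the MOM group and replace the benzhydrylic hydroxyl, giving the phenol sulfone F3. Cs2CO3 with (4-methoxybenzyl)dimethylsulfonium tetrafluoroborate in CH2Cl2 should then eliminate sulfinate to the ortho-quinone methide, and formal (4+1) annulation with the sulfonium ylide should close ring B 2,3-trans. This fallback does not control C3 against the lower half, so 26 should form together with its ring-B stereoisomer F4; the two are diastereomers and are separated by chromatography.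

2. Step 6 (bears the label). What may go wrong: slow oxidative addition and poor alkene binding at the 2,6-dialkoxyaryl–palladium, leading to Suzuki-type transfer or protodehalogenation instead of conjunctive coupling, and insufficient enantiofacial control. The fallback uses known chemistry, sets out from 2 and 5 and returns at 15. Compound 2 is lithiated as in step 2 and aryllithium 3 is added to aldehyde 5 to give the diarylmethanol F5. p-Toluenesulfinic acid with catalytic TsOH in MeOH/CH2Cl2 should remove both MOM groups and install the sulfonyl group, giving the resorcinol sulfone F6. Cs2CO3 with (4-methoxybenzyl)dimethylsulfonium tetrafluoroborate should give, through the ortho-quinone methide and formal (4+1) annulation, the racemic 2,3-trans dihydrobenzofuranol F7. Preparative HPLC on a chiral stationary phase then delivers the (2S,3S) enantiomer 15.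

3. Step 13. What may go wrong: capture of the benzylic cation by the 3,5-dimethoxyphenyl ring of the lower half (Friedel–Crafts closure of a seven-membered ring) or acid-induced reactions of the electron-rich stilbene, in competition with ether formation. The same cation could in principle arise in step 14; there the rings are already closed. The fallback replaces the cationic closure by a stereospecific SN2 closure; it sets out from 24 (isolated by omitting the oxidative work-up of step 12) and returns at 26. HCl (cat.) in MeOH/THF removes the MOM group while the upper half carries carbon–boron and no ionisable benzylic carbon–oxygen bond, giving the phenol boronic ester F8. NaOH/H2O2 then gives the phenol alcohol F9. Mitsunobu reaction (PPh3, DIAD, THF, 0 °C) closes ring B with inversion at the carbinol carbon, which for the anti adduct of step 12 is the 2,3-trans ring of 26.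

**Further compounds**
F1 | step 12 | (2S,3S)-3-(3,5-dimethoxyphenyl)-6-methoxy-2-(4-methoxyphenyl)-4-(4,4,5,5-tetramethyl-1,3,2-dioxaborolan-2-yl)-2,3-dihydro-1-benzofuran | CC1(C)OB(OC1(C)C)c1cc(OC)cc2c1[C@H](c1cc(OC)cc(OC)c1)[C@@H](c1ccc(OC)cc1)O2
F2 | step 12 | [(2S,3S)-3-(3,5-dimethoxyphenyl)-6-methoxy-2-(4-methoxyphenyl)-2,3-dihydro-1-benzofuran-4-yl]{5-[(E)-2-(3,5-dimethoxyphenyl)ethenyl]-2-(methoxymethoxy)phenyl}methanol (both carbinol epimers) | COCOc1ccc(/C=C/c2cc(OC)cc(OC)c2)cc1C(O)c1cc(OC)cc2c1[C@H](c1cc(OC)cc(OC)c1)[C@@H](c1ccc(OC)cc1)O2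
F3 | step 12 | 2-{[(2S,3S)-3-(3,5-dimethoxyphenyl)-6-methoxy-2-(4-methoxyphenyl)-2,3-dihydro-1-benzofuran-4-yl](4-methylbenzenesulfonyl)methyl}-4-[(E)-2-(3,5-dimethoxyphenyl)ethenyl]phenol (both epimers) | Cc1ccc(cc1)S(=O)(=O)C(c1cc(/C=C/c2cc(OC)cc(OC)c2)ccc1O)c1cc(OC)cc2c1[C@H](c1cc(OC)cc(OC)c1)[C@@H](c1ccc(OC)cc1)O2
F4 | step 12 | (2R,3R)-3-[(2S,3S)-3-(3,5-dimethoxyphenyl)-6-methoxy-2-(4-methoxyphenyl)-2,3-dihydro-1-benzofuran-4-yl]-5-[(E)-2-(3,5-dimethoxyphenyl)ethenyl]-2-(4-methoxyphenyl)-2,3-dihydro-1-benzofuran (ring-B diastereomer of 26) | COc1ccc([C@@H]2Oc3ccc(/C=C/c4cc(OC)cc(OC)c4)cc3[C@H]2c2cc(OC)cc3c2[C@H](c2cc(OC)cc(OC)c2)[C@@H](c2ccc(OC)cc2)O3)cc1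
F5 | step 6 | (3,5-dimethoxyphenyl)[4-methoxy-2,6-bis(methoxymethoxy)phenyl]methanol (racemic) | COCOc1cc(OC)cc(OCOC)c1C(O)c1cc(OC)cc(OC)c1
F6 | step 6 | 2-[(3,5-dimethoxyphenyl)(4-methylbenzenesulfonyl)methyl]-5-methoxybenzene-1,3-diol (racemic) | Cc1ccc(cc1)S(=O)(=O)C(c1cc(OC)cc(OC)c1)c1c(O)cc(OC)cc1O
F7 | step 6 | racemic 2,3-trans-3-(3,5-dimethoxyphenyl)-6-methoxy-2-(4-methoxyphenyl)-2,3-dihydro-1-benzofuran-4-ol (both enantiomers) | Oc1cc(OC)cc2c1[C@H](c1cc(OC)cc(OC)c1)[C@@H](c1ccc(OC)cc1)O2.Oc1cc(OC)cc2c1[C@@H](c1cc(OC)cc(OC)c1)[C@H](c1ccc(OC)cc1)O2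
F8 | step 13 | mac ester of (1R,2S)-2-[(2S,3S)-3-(3,5-dimethoxyphenyl)-6-methoxy-2-(4-methoxyphenyl)-2,3-dihydro-1-benzofuran-4-yl]-2-{5-[(E)-2-(3,5-dimethoxyphenyl)ethenyl]-2-hydroxyphenyl}-1-(4-methoxyphenyl)ethylboronic acid | COc1ccc(cc1)[C@H](B1O[C@]2(C)c3cccc4cccc(c34)[C@]2(C)O1)[C@H](c1cc(/C=C/c2cc(OC)cc(OC)c2)ccc1O)c1cc(OC)cc2c1[C@H](c1cc(OC)cc(OC)c1)[C@@H](c1ccc(OC)cc1)O2
F9 | step 13 | 2-{(1S,2R)-1-[(2S,3S)-3-(3,5-dimethoxyphenyl)-6-methoxy-2-(4-methoxyphenyl)-2,3-dihydro-1-benzofuran-4-yl]-2-hydroxy-2-(4-methoxyphenyl)ethyl}-4-[(E)-2-(3,5-dimethoxyphenyl)ethenyl]phenol | COc1ccc(cc1)[C@H](O)[C@H](c1cc(/C=C/c2cc(OC)cc(OC)c2)ccc1O)c1cc(OC)cc2c1[C@H](c1cc(OC)cc(OC)c1)[C@@H](c1ccc(OC)cc1)O2
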